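The data are calculated on assumed constants; scatter was added.

common to all: free catalyst 26 µM

| run | solid substrate | remark | time |
|---|---|---|---|
| Tuesday's | 0.020 M | the very flask that is asked about, followed so far |  |
| Friday's | 0.040 M | run made earlier |  |
| flask | 0.020 M |  | 20 min |

Tuesday's run (percent of the solid substrate charged)

| time / min | target / % | solid substrate / % |
|---|---|---|
| 2.50 | 8.5 | 83.5 |
| 5.00 | 12.5 | 67.0 |
| 6.00 | 14.4 | 61.0 |
| 10.0 | 19.6 | 36.1 |
| 12.0 | 22.0 | 23.4 |
| 15.0 | 26.9 | 5.3 |

Friday's run (percent of the solid substrate charged)

| time / s | target / % | solid substrate / % |
|---|---|---|
| 10.0 | 0.4 | 99.7 |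
| 15.0 | 0.3 | 99.2 |
| 20.0 | 0.8 | 98.6 |
| 30.0 | 0.8 | 98.2 |
| 40.0 | 0.9 | 97.9 |
| 50.0 | 1.3 | 97.1 |

(standard deviation of a reading: 0.3 percentage points)

- given per volume of solution although it is solid: solid substrate
- removed target is counted in
- at the start none of the solid substrate is in solution
- additions bring no volume worth counting

- autumn: at 20 min take out 90% of the target then present, then wait 10 min
- winter: at 20 min add free catalyst, 100% of the amount charged, then wait 10 min
- noon: change nothing and wait 10 min more

* target, in percent of the solid substrate first charged, at 20 min
* the remedy with the largest gain of target, or "none" below 2 percentage points (autumn / winter / noon / none)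
* target present, with what was taken out counted in, in percent of the solid substrate first charged, after autumn
* target present, with what was taken out counted in, in percent of the solid substrate first charged, after winter

1. Start from the slowness of the dissolving. In Tuesday's run, between 6.00 min and 15.0 min, the solid substrate falls at a steady d = 0.0619 min⁻¹ of the charge, while target rises at g = 0.0139 min⁻¹, slower.

2. Divide these two rates. The late share σ, the part of each further point dissolved that stays target (a differential selectivity), is g/d = 22.4%.

3. Compare target with σ times what has dissolved. At 15.0 min Tuesday's flask stands above that by a surplus h = 5.65% of the charge. Read h as material in transit, present while the solid still feeds the solution.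

4. Follow the solid. From 5.3% at 15.0 min, pace d brings it to zero at 15.9 min, earlier than 20 min. Let h drain, and my reckoning for target at 20 min is σ of the charge, 22.4%.

5. Apply σ to the remedies. Autumn removes 20.2% of the charge, and the remainder splits by σ again, so the total is 38.1%, a gain of 16 percentage points. Winter and noon take nothing out, so count each below 2 points and choose autumn.

6. The forecast gave 33.5% now, 52% after autumn and 50% after winter, and chose autumn “Autumn is a narrow, tentative pick.”

7. The flask gives 22.9% now, 37.7% after autumn and 21.3% after winter. The gains are 15 points for autumn, −1.7 points for winter and −0.62 points for noon, so the best is autumn.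

    starting material ⇌ target (K = 15.0, k = 0.0697 s⁻¹)
    target ⇌ isomer of the product A (K = 2.69, k = 0.0104 s⁻¹)
    isomer of the product A + free catalyst ⇌ isomer of the product B + free catalyst, rate k3*[free catalyst]*[isomer of the product A] forward; the back reaction follows from the equilibrium constant (K = 0.350, k = 8800 M⁻¹ s⁻¹)
    solid substrate ⇌ starting material, rate k4*(cs4 - [starting material]) while solid is left; crystals form when [starting material] > cs4 (solubility = 4.20 mM, k = 0.00569 s⁻¹)
    2 free catalyst → spent catalyst A (k = 644 M⁻¹ s⁻¹)
    starting material + free catalyst → spent catalyst B (k = 7.82 M⁻¹ s⁻¹)

Target in this flask stays low because it passes on into isomer of the product A. At 20 min, the run without that passage, both ways, stands at 93.7% against 22.9%. The relaxation half-life of target and isomer of the product A by this step alone, both ways together, is 0.810 min, short against 20 min.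

Carry σ to the neighbour flask, the same charge read at 5.0 min with solid still feeding. σ times the dissolved 33.0%, plus h, gives 13.1%. The computed target there is 12.7%.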